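(The data were generated by integration with made-up constants; the scatter is artificial.)

Start from a small charge: 0.080 M of G, with L at several levels.

| flask | G | L | remark | time |
|---|---|---|---|---|
| Wednesday's | 0.080 M | 0.17 M | run made earlier |  |
| Saturday's | 0.080 M | 0.37 M | run made earlier |  |
| eta | 0.080 M | 0.240 M |  | 15 h |
| theta | 0.080 M | 0.120 M |  | 15 h |

| run | time / h | E / % | X / % | G / % |
|---|---|---|---|---|
| Wednesday's | 0.500 | 3.5 | 0.6 | 72.0 |
| Wednesday's | 1.50 | 8.7 | 0.7 | 42.4 |
| Wednesday's | 3.00 | 11.2 | 2.5 | 27.2 |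
| Wednesday's | 5.00 | 13.1 | 5.4 | 21.8 |
| Wednesday's | 6.00 | 14.1 | 6.2 | 19.6 |
| Wednesday's | 8.00 | 12.2 | 9.7 | 18.9 |
| Wednesday's | 10.0 | 13.1 | 12.5 | 17.6 |
| Saturday's | 0.833 | 11.0 | 2.3 | 54.1 |
| Saturday's | 1.33 | 13.4 | 2.5 | 39.6 |
| Saturday's | 2.00 | 16.6 | 5.6 | 28.7 |
| Saturday's | 3.00 | 16.3 | 10.7 | 21.3 |
| Saturday's | 5.00 | 16.0 | 18.5 | 15.7 |
| Saturday's | 6.00 | 15.0 | 22.5 | 13.4 |
| Saturday's | 10.0 | 12.2 | 34.7 | 12.2 |

(each reading ± 0.5 percentage points)

- which of these holds the largest part of the G at the end of eta (X / G / E)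
- which of these holds the largest part of the G at the end of theta (X / G / E)
- amount of E at the end of eta, in percent of the G charged



Read both earlier runs against one quantity: the dose, meaning the L charged times the time elapsed, 216 M·min at the end of eta. Draw eta's curve from the runs at equal dose.

Begin at the start. Wednesday's first reading has E at 3.5% after a dose of 306 M·s, and eta reaches that dose in 0.354 h.

Then find the knee. Saturday's E reads 16.6%, 16.3% and 16.0% at doses of 44.4 M·min, 66.6 M·min and 111 M·min, so its knee is broad. Wednesday's last readings of E, 14.1%, 12.2% and 13.1%, show no clear top. Put eta's broad top between 3.08 h and 7.71 h. Take equal doses as a rough guide: near a dose of 1840 M·s, G reads 27.2% in Wednesday's run and 39.6% in Saturday's.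

Next mark the crossing. X has passed E by Saturday's 5.00 h, a dose of 111 M·min, which eta reaches at 7.71 h.

Now join the end. Saturday's last reading has a dose of 222 M·min, close to eta's. Commit to its values for eta: X at 34.7%, ahead of G and E, each at 12.2%. Theta ends at 108 M·min, close to Wednesday's last 102 M·min. Expect G ahead there, as in that reading, at 17.6%.

The forecast gives X for eta, G for theta and 12.3% of E in eta: “Among the listed species, X leads in eta and G in theta.”

    G + L ⇌ D + E (K = 4.90, k = 0.590 L mol⁻¹ h⁻¹)
    E + L ⇌ D + X (K = 46.0, k = 0.750 L mol⁻¹ h⁻¹)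
    2 G → Q (k = 0.570 L mol⁻¹ h⁻¹)
    G ⇌ J (K = 2.30, k = 0.520 h⁻¹)

Eta ends with X ahead at 29.7%, and E at 12.1%, against the 12.2% taken from Saturday's run. In eta, E is made 1.19 times as fast as it is used at 3.57 h, and 0.816 times as fast at 15.0 h, so its top lies between those times. Theta ends with G ahead at 17.8%, E at 12.8% and X at 11.9%, where Wednesday's last reading showed 17.6%, 13.1% and 12.5%.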